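I had 3 questions to answer and wanted one number to answer them with.

- west: left-handed substrate 0.26 M; right-handed substrate 0.26 M; partner 2.5 equiv; racemization catalyst 0.22 mol%; precatalyst 10 mol%; impurity 0.14 mM; run made earlier
- flask: left-handed substrate 0.13 M; partner 2.50 equiv; racemization catalyst 0.22 mol%; precatalyst 10 mol%; impurity 0.14 mM; right-handed substrate 0.13 M; time 5.0 min

west run (percent of the left-handed substrate and right-handed substrate together charged)

| time / s | left-handed product / % | right-handed product / % | left-handed substrate / % |
|---|---|---|---|
| 15.0 | 50 | 7 | 10 |
| 30.0 | 67 | 13 | 2 |
| 50.0 | 71 | 19 | 0 |
| 60.0 | 74 | 19 | 0 |
| 80.0 | 72 | 18 | 3 |
| 90.0 | 76 | 21 | 0 |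

(readings scatter by 2 percentage points)

- free catalyst is single-handed; left-handed substrate and right-handed substrate are mirror images of each other, charged as a racemate, each of them at the stated concentration
- steps thought possible: left-handed substrate + racemization catalyst <-> right-handed substrate + racemization catalyst; racemization catalyst + impurity -> spent catalyst; partner + free catalyst + right-handed substrate -> free catalyst + right-handed product; partner + free catalyst + left-handed substrate -> free catalyst + left-handed product; partner + precatalyst -> free catalyst + spent reagent
- an excess is below zero if the other one leads
- no earlier run changes the charge of precatalyst; that part of a forecast is a guess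
- no earlier run changes the charge of racemization catalyst; that part of a forecast is a guess

- left-handed product and right-handed product together, in percent of the left-handed substrate and right-handed substrate charged together, at 5.0 min
- excess of left-handed product over right-handed product in the product at 5.0 min
- whether the exchange between left-handed substrate and right-handed substrate keeps pace with the reaction: how far the product's excess at 5.0 min gets from its value without exchange to its value with instant exchange (above 80% keeps pace, below 20% hardly takes part, else lags behind)

Right-handed substrate has two exits, each first order in it: it crosses over to left-handed substrate, or it becomes right-handed product. Dividing the amount gone by one exit by the amount gone by the other removes time. Left-handed product plus left-handed substrate, above the half charged, counts what crossed, so the last 4 west readings give a ratio of 1.25 of what crossed to right-handed product. I called this the crossing odds. The west reading at 15.0 s gives 1.43, the same within the scatter. Once the substrates are nearly used up, the product's excess is the odds divided by one plus the odds.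

For the flask, I took live racemization catalyst as its charge minus the impurity: 0.146 mM against 0.432 mM in west. Reaction slows fourfold if free catalyst is present at once, but by 2.83 if it is still forming from precatalyst and partner. So one number was not enough: I estimated the flask's odds at between 1.19 and 1.69, an excess between 54.3% and 62.8%. I expected the exchange to lag behind, and the yield to match west at 80.0 s to 90.0 s, 90.0% to 97.0%.

The forecast gave 95% and 62% (54% to 69%), lags behind, holding that “exchange falls only about 2.3-fold”.

The flask gave 97.5% and 57.0%; the exchange lags behind, 60% of the way.

    left-handed substrate + racemization catalyst ⇌ right-handed substrate + racemization catalyst, rate k1*[racemization catalyst]*[left-handed substrate] forward; the back reaction follows from the equilibrium constant (k = 53.0 M⁻¹ s⁻¹)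
    racemization catalyst + impurity → spent catalyst (k = 44000 M⁻¹ s⁻¹)
    partner + free catalyst + right-handed substrate → free catalyst + right-handed product (k = 5.30 M⁻² s⁻¹)
    partner + free catalyst + left-handed substrate → free catalyst + left-handed product (k = 81.0 M⁻² s⁻¹)
    partner + precatalyst → free catalyst + spent reagent (k = 0.0550 M⁻¹ s⁻¹)

The flask's own crossing odds came to 1.28, below the top of my estimate, 1.69. At 0.500 min, with 46.2% of the substrates reacted, free catalyst stood at 35.4% of the catalyst charged. For the neighbouring flask with 4 mol% of precatalyst, I stretched the odds by the root of the loading ratio, to 2.02, an excess of 66.9%; that flask gave 68.0%.

All runs were computed from invented constants; noise was put on by code.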